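Ring A is a benzoate in which C1 (CO2H), C6 (O-aryl), C5-H and C4-H match C3 to C6 of a 4-aryloxy-2-pyrone-3-carboxylate, and C2 (OMe) with C3 (side chain) match the carbonyl and α-carbon of a β-silyloxy ester whose β-carbon is the benzylic stereocentre.
Key disconnection: ring A bonds C1–C2 and C3–C4, opened to the pyrone and the silyl ketene acetal of that ester; CO2 and methanol are lost on aromatisation.
Diaryl ether O–C6: made at the pyrone stage by addition–elimination of the ring B phenoxide on a 4-chloropyrone; the pyrone ring comes from dibenzyl malonate and (E)-3-ethoxyacryloyl chloride.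
Side chain: acetoacetate dianion plus acetone, then (S)-BINAP–ruthenium hydrogenation sets the only stereocentre (S).
Ring order: ring B is bought as an arene, the pyrone ring is made second, ring A last; then O-methylation, hydrogenolysis of both benzyl groups and fluoride desilylation.

Key step: step 12

Assumption: 2-hydroxy-3-methoxy-5-methylbenzaldehyde (compound 1) is taken as a catalogue compound.
Abbreviations in names: ArB-oxy = 2-(benzyloxy)-6-[(tert-butyldimethylsilyloxy)methyl]-4-methylphenoxy; R* = (1S)-3-methyl-1,3-bis(triethylsilyloxy)butyl.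

Step 1
Reactants: 1 2-hydroxy-3-methoxy-5-methylbenzaldehyde
Product: 2 2,3-dihydroxy-5-methylbenzaldehyde
Conditions: BBr3 (2.2 equiv), CH2Cl2, −78 → 0 °C; H2O
Reagents that add atoms: none
Why: Lewis acid demethylation of an aryl methyl ether, in which boron binds the ether oxygen and bromide removes the methyl group by SN2 while the aldehyde and the aryl methyl group stay untouched at low temperature.

Step 2
Reactants: 2 2,3-dihydroxy-5-methylbenzaldehyde
Product: 3 3-(benzyloxy)-2-hydroxy-5-methylbenzaldehyde
Conditions: NaH (2.2 equiv), DMSO/THF, 0 °C → rt; BnBr (1.0 equiv); AcOH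
Reagents that add atoms: benzyl bromide, BrCc1ccccc1
Why: Williamson ether synthesis on the dianion, in which the 2-oxide is conjugated with the formyl group and held in a sodium chelate, so the 3-oxide is the more nucleophilic site and one equivalent of benzyl bromide should give the 3-benzyl ether, as is known for 2,3-dihydroxybenzaldehyde.

Step 3
Reactants: 3 3-(benzyloxy)-2-hydroxy-5-methylbenzaldehyde
Product: 4 2-(benzyloxy)-6-(hydroxymethyl)-4-methylphenol
Conditions: NaBH4, MeOH/THF, 0 °C
Reagents that add atoms: none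
Why: Borohydride reduction of the aldehyde, the only reducible group in the molecule.

Step 4
Reactants: 4 2-(benzyloxy)-6-(hydroxymethyl)-4-methylphenol
Product: 5 2-(benzyloxy)-6-[(tert-butyldimethylsilyloxy)methyl]-4-methylphenol
Conditions: tBuMe2SiCl (1.05 equiv), imidazole, CH2Cl2, 0 °C
Reagents that add atoms: tert-butyldimethylsilyl chloride, CC(C)(C)[Si](C)(C)Cl
Why: Silylation of the unhindered primary benzylic alcohol is much faster than that of a phenol flanked by two ortho substituents, so one equivalent of silyl chloride should leave the phenol free.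

Step 5
Reactants: 6 dibenzyl malonate; 7 (E)-3-ethoxyacryloyl chloride
Product: 8 dibenzyl 2-[(E)-3-ethoxyprop-2-enoyl]malonate (enolised)
Conditions: MgCl2 (1.0 equiv), Et3N (2.1 equiv), MeCN, 0 °C; 7 (1.1 equiv), 0 °C → rt; cold 1 M HCl wash
Reagents that add atoms: none
Why: C-Acylation of a magnesium malonate enolate formed by soft enolisation, in which the acid chloride carbonyl is far more electrophilic than the β-carbon of the ethoxyacrylate and the magnesium chelate of the product prevents a second acylation.

Step 6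
Reactants: 8 dibenzyl 2-[(E)-3-ethoxyprop-2-enoyl]malonate
Product: 10 benzyl 4-hydroxy-2-oxo-2H-pyran-3-carboxylate, via 2-benzyloxy-4-pyranone 9 (not isolated)
Conditions: CF3CO2H/CH2Cl2 (1:1), rt
Reagents that add atoms: none
Why: Acid-promoted 6-endo ring closure of an ester carbonyl oxygen onto the protonated β-ethoxy enone (addition–elimination with loss of ethanol, analogous to the acid cyclisation of 3-alkoxyallylidene malonates to 2-pyrone-3-carboxylates) gives 9, whose O-benzyl group is lost from the 4-hydroxypyrylium ion to trifluoroacetate while the ordinary benzyl ester is stable to this acid.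

Step 7
Reactants: 10 benzyl 4-hydroxy-2-oxo-2H-pyran-3-carboxylate; 5 2-(benzyloxy)-6-[(tert-butyldimethylsilyloxy)methyl]-4-methylphenol
Product: 12 benzyl 4-{2-(benzyloxy)-6-[(tert-butyldimethylsilyloxy)methyl]-4-methylphenoxy}-2-oxo-2H-pyran-3-carboxylate, via chloropyrone 11 (not isolated)
Conditions: (COCl)2 (1.3 equiv), DMF (cat.), CH2Cl2, 0 °C → rt; evaporate; 5 (1.0 equiv), Cs2CO3 (1.5 equiv), MeCN, 0 °C → rt
Reagents that add atoms: none
Why: Vilsmeier-type conversion of the vinylogous acid into the vinylogous acid chloride, then addition–elimination of the phenoxide at C4, which is activated by both carbonyl groups and where loss of chloride makes substitution the productive path.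

Step 8
Reactants: 13 methyl acetoacetate; 14 acetone
Product: 15 methyl 5-hydroxy-5-methyl-3-oxohexanoate
Conditions: LiN(iPr)2 (2.1 equiv), THF, 0 °C; acetone, −78 °C; AcOH
Reagents that add atoms: none
Why: Aldol addition of the acetoacetate dianion, whose more basic terminal carbanion attacks the ketone, giving an achiral δ-hydroxy-β-keto ester.

Step 9
Reactants: 15 methyl 5-hydroxy-5-methyl-3-oxohexanoate
Product: 16 methyl (3S)-3,5-dihydroxy-5-methylhexanoate
Conditions: RuCl2[(S)-BINAP] (0.5 mol%), H2 (10 atm), MeOH, 40 °C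
Reagents that add atoms: none
Why: Noyori asymmetric hydrogenation of a β-keto ester, in which ketone and ester carbonyl chelate the ruthenium hydride and the (S)-BINAP ligand directs hydride to the face that gives the (S)-alcohol, the same sense as (S)-3-hydroxybutanoate from methyl acetoacetate.

Step 10
Reactants: 16 methyl (3S)-3,5-dihydroxy-5-methylhexanoate
Product: 17 methyl (3S)-5-methyl-3,5-bis(triethylsilyloxy)hexanoate
Conditions: Et3SiOTf (2.5 equiv), 2,6-lutidine, CH2Cl2, −78 → 0 °C
Reagents that add atoms: triethylsilyl trifluoromethanesulfonate, CC[Si](CC)(CC)OS(=O)(=O)C(F)(F)F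
Why: A silyl triflate with 2,6-lutidine silylates the secondary and the tertiary alcohol alike, and the stereocentre is not involved.

Step 11
Reactants: 17 methyl (3S)-5-methyl-3,5-bis(triethylsilyloxy)hexanoate
Product: 18 (1E,3S)-1-methoxy-5-methyl-3,5-bis(triethylsilyloxy)-1-(trimethylsilyloxy)hex-1-ene
Conditions: 17 and Me3SiCl (1.5 equiv) in THF, −78 °C; LiN(iPr)2 (1.2 equiv) added; evaporate, pentane, filter under argon; used crude
Reagents that add atoms: chlorotrimethylsilane, C[Si](C)(C)Cl
Why: Kinetic ester enolisation with in situ silyl chloride quench, as for an Ireland–Claisen ketene acetal, traps the enolate at −78 °C before the β-silyloxy group can be eliminated, and the mainly E geometry is of no consequence because both alkene carbons become aromatic.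

Step 12
Reactants: 12 benzyl 4-(ArB-oxy)-2-oxo-2H-pyran-3-carboxylate; 18 (1E,3S)-1-methoxy-5-methyl-3,5-bis(triethylsilyloxy)-1-(trimethylsilyloxy)hex-1-ene
Product: 22 benzyl 6-(ArB-oxy)-2-hydroxy-3-R*-benzoate, via lactone-bridged cycloadduct 19 (not isolated), via cyclohexadiene ketal 20 (not isolated), via aryl trimethylsilyl ether 21 (not isolated)
Conditions: 18 (2.5 equiv), toluene, 110 °C, sealed tube, argon; then citric acid, THF/H2O, 0 °C
Reagents that add atoms: none
Why: This is an inverse-electron-demand Diels–Alder reaction of the kind known for 3-alkoxycarbonyl-2-pyrones and 1,1-dioxygenated alkenes: the electron-rich C2 of 18 bonds to the free C6 of pyrone 12, the terminus that is vinylogous to both carbonyl groups, and the acetal carbon closes onto C3 in the same asynchronous step to give bridged lactone 19. Cycloreversion of 19 expels CO2, the mixed ketal 20 loses methanol through an oxygen-stabilised cyclohexadienyl cation to give silyl ether 21, and citric acid frees the phenol (ketal that survives the heating collapses in the same work-up through the dienone). Ring A is therefore closed by an intermolecular [4+2] cycloaddition that makes its C3–C4 and C1–C2 bonds, followed by aromatisation. No lasting stereocentre is made, because the four sp3 carbons of 19 all end as aromatic carbons, and the (S)-carbinol carbon, allylic in 18 and benzylic in 22, is never part of a reacting bond. The step needs bonding across C3 and C6 of the pyrone with the acetal carbon next to the ester, not addition–elimination at C4 with loss of the ring B phenoxide; the unsubstituted C6, the matched polarisation of the two partners and the absence of a Lewis acid should secure this.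

Step 13
Reactants: 22 benzyl 6-(ArB-oxy)-2-hydroxy-3-R*-benzoate
Product: 23 benzyl 6-(ArB-oxy)-2-methoxy-3-R*-benzoate
Conditions: MeI, K2CO3, DMF, rt
Reagents that add atoms: iodomethane, CI
Why: Williamson methylation of the phenoxide of the salicylate, the only acidic OH group in the molecule.

Step 14
Reactants: 23 benzyl 6-(ArB-oxy)-2-methoxy-3-R*-benzoate
Product: 24 6-{2-hydroxy-6-[(tert-butyldimethylsilyloxy)methyl]-4-methylphenoxy}-2-methoxy-3-R*-benzoic acid
Conditions: H2 (1 atm), 10% Pd/C, EtOAc, rt
Reagents that add atoms: none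
Why: Hydrogenolysis over palladium cleaves the benzyl ester and the aryl benzyl ether, while the hindered benzylic silyl ethers and the diaryl ether are left alone in a non-protic solvent.

Step 15
Reactants: 24 6-{2-hydroxy-6-[(tert-butyldimethylsilyloxy)methyl]-4-methylphenoxy}-2-methoxy-3-R*-benzoic acid
Product: 25 3-[(1S)-1,3-dihydroxy-3-methylbutyl]-6-[2-hydroxy-6-(hydroxymethyl)-4-methylphenoxy]-2-methoxybenzoic acid (target)
Conditions: Bu4NF (5 equiv), THF, 0 °C → rt; AcOH; reverse-phase chromatography
Reagents that add atoms: none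
Why: Fluoride cleaves the three silyl ethers through Si–F bond formation without acid, so the electron-rich benzylic alcohol cannot ionise and the stereocentre is kept.

Compound list
1 | 2-hydroxy-3-methoxy-5-methylbenzaldehyde | COc1cc(C)cc(C=O)c1O | starting material
2 | 2,3-dihydroxy-5-methylbenzaldehyde | Cc1cc(O)c(O)c(C=O)c1 | intermediate
3 | 3-(benzyloxy)-2-hydroxy-5-methylbenzaldehyde | Cc1cc(OCc2ccccc2)c(O)c(C=O)c1 | intermediate
4 | 2-(benzyloxy)-6-(hydroxymethyl)-4-methylphenol | Cc1cc(CO)c(O)c(OCc2ccccc2)c1 | intermediate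
5 | 2-(benzyloxy)-6-[(tert-butyldimethylsilyloxy)methyl]-4-methylphenol | Cc1cc(CO[Si](C)(C)C(C)(C)C)c(O)c(OCc2ccccc2)c1 | intermediate
6 | dibenzyl malonate | O=C(CC(=O)OCc1ccccc1)OCc1ccccc1 | starting material
7 | (E)-3-ethoxyacryloyl chloride | CCO/C=C/C(=O)Cl | starting material
8 | dibenzyl 2-[(E)-3-ethoxyprop-2-enoyl]malonate | CCO/C=C/C(=O)C(C(=O)OCc1ccccc1)C(=O)OCc1ccccc1 | intermediate
9 | benzyl 2-(benzyloxy)-4-oxo-4H-pyran-3-carboxylate (not isolated) | O=C(OCc1ccccc1)C1=C(OCc2ccccc2)OC=CC1=O | intermediate
10 | benzyl 4-hydroxy-2-oxo-2H-pyran-3-carboxylate | O=C(OCc1ccccc1)C1=C(O)C=COC1=O | intermediate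
11 | benzyl 4-chloro-2-oxo-2H-pyran-3-carboxylate (not isolated) | O=C(OCc1ccccc1)C1=C(Cl)C=COC1=O | intermediate
12 | benzyl 4-{2-(benzyloxy)-6-[(tert-butyldimethylsilyloxy)methyl]-4-methylphenoxy}-2-oxo-2H-pyran-3-carboxylate | O=C(OCc1ccccc1)C1=C(Oc2c(OCc3ccccc3)cc(C)cc2CO[Si](C)(C)C(C)(C)C)C=COC1=O | intermediate
13 | methyl acetoacetate | CC(=O)CC(=O)OC | starting material
14 | acetone | CC(C)=O | starting material
15 | methyl 5-hydroxy-5-methyl-3-oxohexanoate | COC(=O)CC(=O)CC(C)(C)O | intermediate
16 | methyl (3S)-3,5-dihydroxy-5-methylhexanoate | COC(=O)C[C@@H](O)CC(C)(C)O | intermediate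
17 | methyl (3S)-5-methyl-3,5-bis(triethylsilyloxy)hexanoate | COC(=O)C[C@@H](O[Si](CC)(CC)CC)CC(C)(C)O[Si](CC)(CC)CC | intermediate
18 | (1E,3S)-1-methoxy-5-methyl-3,5-bis(triethylsilyloxy)-1-(trimethylsilyloxy)hex-1-ene | CO/C(O[Si](C)(C)C)=C\[C@@H](O[Si](CC)(CC)CC)CC(C)(C)O[Si](CC)(CC)CC | intermediate
19 | benzyl 5-{2-(benzyloxy)-6-[(tert-butyldimethylsilyloxy)methyl]-4-methylphenoxy}-8-methoxy-7-[(1S)-3-methyl-1,3-bis(triethylsilyloxy)butyl]-3-oxo-8-(trimethylsilyloxy)-2-oxabicyclo[2.2.2]oct-5-ene-4-carboxylate (diastereomer mixture at the ring carbons; not isolated) | O=C1OC2C=C(Oc3c(OCc4ccccc4)cc(C)cc3CO[Si](C)(C)C(C)(C)C)C1(C(=O)OCc1ccccc1)C(OC)(O[Si](C)(C)C)C2[C@@H](O[Si](CC)(CC)CC)CC(C)(C)O[Si](CC)(CC)CC | intermediate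
20 | benzyl 2-{2-(benzyloxy)-6-[(tert-butyldimethylsilyloxy)methyl]-4-methylphenoxy}-6-methoxy-5-[(1S)-3-methyl-1,3-bis(triethylsilyloxy)butyl]-6-(trimethylsilyloxy)cyclohexa-1,3-diene-1-carboxylate (diastereomer mixture at C5 and C6; not isolated) | O=C(OCc1ccccc1)C1=C(Oc2c(OCc3ccccc3)cc(C)cc2CO[Si](C)(C)C(C)(C)C)C=CC([C@@H](O[Si](CC)(CC)CC)CC(C)(C)O[Si](CC)(CC)CC)C1(OC)O[Si](C)(C)C | intermediate
21 | benzyl 6-{2-(benzyloxy)-6-[(tert-butyldimethylsilyloxy)methyl]-4-methylphenoxy}-3-[(1S)-3-methyl-1,3-bis(triethylsilyloxy)butyl]-2-(trimethylsilyloxy)benzoate (not isolated) | C[Si](C)(C)Oc1c([C@@H](O[Si](CC)(CC)CC)CC(C)(C)O[Si](CC)(CC)CC)ccc(Oc2c(OCc3ccccc3)cc(C)cc2CO[Si](C)(C)C(C)(C)C)c1C(=O)OCc1ccccc1 | intermediate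
22 | benzyl 6-{2-(benzyloxy)-6-[(tert-butyldimethylsilyloxy)methyl]-4-methylphenoxy}-2-hydroxy-3-[(1S)-3-methyl-1,3-bis(triethylsilyloxy)butyl]benzoate | Oc1c([C@@H](O[Si](CC)(CC)CC)CC(C)(C)O[Si](CC)(CC)CC)ccc(Oc2c(OCc3ccccc3)cc(C)cc2CO[Si](C)(C)C(C)(C)C)c1C(=O)OCc1ccccc1 | intermediate
23 | benzyl 6-{2-(benzyloxy)-6-[(tert-butyldimethylsilyloxy)methyl]-4-methylphenoxy}-2-methoxy-3-[(1S)-3-methyl-1,3-bis(triethylsilyloxy)butyl]benzoate | COc1c([C@@H](O[Si](CC)(CC)CC)CC(C)(C)O[Si](CC)(CC)CC)ccc(Oc2c(OCc3ccccc3)cc(C)cc2CO[Si](C)(C)C(C)(C)C)c1C(=O)OCc1ccccc1 | intermediate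
24 | 6-{2-hydroxy-6-[(tert-butyldimethylsilyloxy)methyl]-4-methylphenoxy}-2-methoxy-3-[(1S)-3-methyl-1,3-bis(triethylsilyloxy)butyl]benzoic acid | COc1c([C@@H](O[Si](CC)(CC)CC)CC(C)(C)O[Si](CC)(CC)CC)ccc(Oc2c(O)cc(C)cc2CO[Si](C)(C)C(C)(C)C)c1C(=O)O | intermediate
25 | 3-[(1S)-1,3-dihydroxy-3-methylbutyl]-6-[2-hydroxy-6-(hydroxymethyl)-4-methylphenoxy]-2-methoxybenzoic acid | COc1c([C@@H](O)CC(C)(C)O)ccc(Oc2c(O)cc(C)cc2CO)c1C(=O)O | target

Total step count: 15.
Longest linear sequence: 9 steps (steps 1 to 4, then 7, 12, 13, 14 and 15).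

Steps most likely to fail

Step 12. The cycloaddition may be slow, because the aryloxy donor at C4 lowers the electrophilicity of the diene and the nucleophilic carbon of 18 is trisubstituted and carries a branched chain. Conjugate addition at C4 with loss of the ring B phenoxide may compete, and 18 may lose silanol from its allylic position on heating. Loss of trimethylsilanol in place of methanol from the ketal would give 23 directly, which is harmless. The methanol set free also consumes ketene acetal, hence the excess of 18.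
Fallback: this sets out from 12 and keeps the pyrone cycloaddition, but builds the side chain afterwards. Trimethylsilyl acetate is converted with LiN(iPr)2 and Me3SiCl into 1,1-bis(trimethylsilyloxy)ethene F1, the unsubstituted and most reactive partner of this class, which has no allylic leaving group. Heating it with 12 should give, after loss of CO2 and trimethylsilanol and mild acid work-up, benzyl 6-(ArB-oxy)-2-hydroxybenzoate F2. Magnesium-mediated ortho-formylation (MgCl2, Et3N, paraformaldehyde, MeCN, reflux) at C3, the only free ortho position of the phenol, gives benzyl 6-(ArB-oxy)-3-formyl-2-hydroxybenzoate F3. MeI with K2CO3 gives the methyl ether aldehyde F4. Brown methallylation with the enantiomer of B-methallyldiisopinocampheylborane that delivers the (S)-alcohol (ethanolamine work-up) gives the homoallylic alcohol F5. Mukaiyama hydration of the 1,1-disubstituted alkene (Co(acac)2, PhSiH3, O2) gives the diol F6. Et3SiOTf with 2,6-lutidine returns to the route at 23.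

Step 6. The ring closure may stall at the neutral pyranone 9, both benzyl groups may be lost on longer exposure to acid, or the enol ether may be hydrolysed and the acyl group cleaved before the ring closes.
Fallback: this sets out from 8 and moves the chlorination in front of the ring closure. Oxalyl chloride with catalytic DMF converts the enol of 8 into dibenzyl 2-[(2E)-1-chloro-3-ethoxyprop-2-en-1-ylidene]malonate F7. Acid treatment of this 3-alkoxyallylidene malonate, the established way to 2-pyrone-3-carboxylates, closes the ring through an ester carbonyl oxygen. The 2-benzyloxypyrylium ion that results has no neutral pyranone form to rest in and loses its benzyl group at once. The route is rejoined at chloropyrone 11, which enters the second stage of step 7.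

Step 11. The lithium enolate may expel triethylsilanolate from the β-position, which gives the enoate and destroys the stereocentre. The ketene acetal may also be hydrolysed during isolation, or be silylated on carbon.

Further compounds
F1 | step 12 | 1,1-bis(trimethylsilyloxy)ethene | C=C(O[Si](C)(C)C)O[Si](C)(C)C
F2 | step 12 | benzyl 6-{2-(benzyloxy)-6-[(tert-butyldimethylsilyloxy)methyl]-4-methylphenoxy}-2-hydroxybenzoate | Oc1cccc(Oc2c(OCc3ccccc3)cc(C)cc2CO[Si](C)(C)C(C)(C)C)c1C(=O)OCc1ccccc1
F3 | step 12 | benzyl 6-{2-(benzyloxy)-6-[(tert-butyldimethylsilyloxy)methyl]-4-methylphenoxy}-3-formyl-2-hydroxybenzoate | Oc1c(C=O)ccc(Oc2c(OCc3ccccc3)cc(C)cc2CO[Si](C)(C)C(C)(C)C)c1C(=O)OCc1ccccc1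
F4 | step 12 | benzyl 6-{2-(benzyloxy)-6-[(tert-butyldimethylsilyloxy)methyl]-4-methylphenoxy}-3-formyl-2-methoxybenzoate | COc1c(C=O)ccc(Oc2c(OCc3ccccc3)cc(C)cc2CO[Si](C)(C)C(C)(C)C)c1C(=O)OCc1ccccc1
F5 | step 12 | benzyl 6-{2-(benzyloxy)-6-[(tert-butyldimethylsilyloxy)methyl]-4-methylphenoxy}-3-[(1S)-1-hydroxy-3-methylbut-3-en-1-yl]-2-methoxybenzoate | COc1c([C@@H](O)CC(C)=C)ccc(Oc2c(OCc3ccccc3)cc(C)cc2CO[Si](C)(C)C(C)(C)C)c1C(=O)OCc1ccccc1
F6 | step 12 | benzyl 6-{2-(benzyloxy)-6-[(tert-butyldimethylsilyloxy)methyl]-4-methylphenoxy}-3-[(1S)-1,3-dihydroxy-3-methylbutyl]-2-methoxybenzoate | COc1c([C@@H](O)CC(C)(C)O)ccc(Oc2c(OCc3ccccc3)cc(C)cc2CO[Si](C)(C)C(C)(C)C)c1C(=O)OCc1ccccc1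
F7 | step 6 | dibenzyl 2-[(2E)-1-chloro-3-ethoxyprop-2-en-1-ylidene]malonate | CCO/C=C/C(Cl)=C(C(=O)OCc1ccccc1)C(=O)OCc1ccccc1
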